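**Plan**

1. Numbering (germacrane): C1 ketone, C2=C3 furanone alkene with C3 on the ring oxygen, C4=C5 Z-alkene (C15 on C4), C6 lactone carbinol, C7, C8 (isovalerate), C9 (acetate), quaternary C10 (C14), C11/C12/C13 methylene lactone; α is the face of H7 and of the furanone oxygen at C10, β the face of H6, C11 and C14.
2. Enabling feature: C8 and C9, the only adjacent oxygen-bearing sp3 carbons of the ten-membered carbocycle C1–C10, lie between C7 of the lactone ring and quaternary C10 of the furanone ring, each of which can carry a vinyl group; a C8=C9 alkene is the retron of both C–O bonds and its formation closes the carbocycle.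
3. Cuts, in retrosynthetic order: C9–OAc and C8–O-isovaleryl (the latter with inversion) back to the cis-8α,9α-diol; C8=C9 (ring-closing metathesis); furanone O–C3 (gold cyclisation of a hydroxy-ynone); C1–C2 (acid chloride plus terminal alkyne); lactone C12–O and C6–C7 (allylboration).
4. Forward order: lactone ring (steps 7 and 8), union of the two halves at C1–C2 (step 9), furanone ring (step 11), ten-membered carbocycle (step 12), then the two oxygens and the two esters.
5. Stereochemistry: C10 from a ligand-controlled palladium allylic etherification; C7 and C6 from a phosphoric-acid-catalysed chair allylboration (cis), C6 then inverted by Mitsunobu relactonisation to the trans lactone; C9 from α-face osmylation of the new Z-alkene, C8 from the same osmylation followed by Mitsunobu inversion; the Z-C4=C5 alkene is bought with the enynol.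
6. The new alkene also lies in a nine-membered oxacycle (C3 to C10 through the furanone oxygen) that already holds the Z-C4=C5 alkene, so only its Z isomer is expected; the threo 8β,9α pattern is therefore built by syn-dihydroxylation plus one inversion.

Key step: step 12

Assumption: the ligand of step 1 and the phosphoric acid of step 7 are written as the enantiomers taken to give the configurations drawn; if either sense of induction proves opposite, the mirror-image catalyst is used and nothing else changes.

**Route**

Step 1
Reactants: 1 2-methyl-2-vinyloxirane (racemic)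
Product: 2 (R)-2-[(4-methoxybenzyl)oxy]-2-methylbut-3-en-1-ol
Conditions: Pd2(dba)3·CHCl3 (1 mol%), (S,S)-N,N'-(cyclohexane-1,2-diyl)bis[2-(diphenylphosphino)benzamide] (3 mol%), BEt3 (1 mol%), 4-MeOC6H4CH2OH (1.1 equiv), CH2Cl2, rt
Reagents that add atoms: 4-methoxybenzyl alcohol, COc1ccc(CO)cc1
Why: Palladium-catalysed dynamic kinetic asymmetric allylic etherification, in which zerovalent palladium opens the racemic vinyl epoxide to rapidly interconverting π-allyl–Pd complexes, the borane ties the alcohol to the alkoxide and delivers it to the tertiary terminus, and the chiral ligand pocket decides which π-face is attacked, which sets quaternary C10 as R.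

Step 2
Reactants: 2 (R)-2-[(4-methoxybenzyl)oxy]-2-methylbut-3-en-1-ol
Product: 4 (R)-2-[(4-methoxybenzyl)oxy]-2-methylbut-3-enoic acid, via aldehyde 3 (not isolated)
Conditions: TEMPO (20 mol%), PhI(OAc)2 (2.2 equiv), MeCN–H2O (1:1), rt
Reagents that add atoms: water, O
Why: Oxoammonium (TEMPO) oxidation with PhI(OAc)2 as terminal oxidant should take the primary alcohol through the aldehyde hydrate to the acid without touching the PMB ether or the vinyl group, and the fully substituted α-carbon cannot epimerise.

Step 3
Reactants: 5 (Z)-3-methylpent-2-en-4-yn-1-ol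
Product: 6 (Z)-3-methylpent-2-en-4-ynal
Conditions: MnO2 (activated, 15 equiv), CH2Cl2, 0 °C to rt; filtered and used at once
Reagents that add atoms: none
Why: Heterogeneous MnO2 oxidation is selective for allylic alcohols and, being neither acidic nor basic, should keep the Z geometry of the enyne on the way to the aldehyde.

Step 4
Reactants: 7 acrolein; 8 methyl acrylate
Product: 9 methyl 3-hydroxy-2-methylidenepent-4-enoate (racemic)
Conditions: DABCO (10 mol%), methyl acrylate (1.5 equiv), neat, 0 °C to rt
Reagents that add atoms: none
Why: Baylis–Hillman reaction, in which the tertiary amine adds to methyl acrylate to give an ammonium enolate that adds 1,2 to the more electrophilic acrolein and then expels the amine; the racemic carbinol centre is erased in step 6.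

Step 5
Reactants: 9 methyl 3-hydroxy-2-methylidenepent-4-enoate
Product: 10 methyl 3-acetoxy-2-methylidenepent-4-enoate (racemic)
Conditions: Ac2O (1.2 equiv), DMAP (5 mol%), Et3N, CH2Cl2, 0 °C
Reagents that add atoms: acetic anhydride, CC(=O)OC(C)=O
Why: DMAP-catalysed acylation turns the secondary allylic alcohol into the acetate that serves as the leaving group for palladium in the next step.

Step 6
Reactants: 10 methyl 3-acetoxy-2-methylidenepent-4-enoate
Product: 11 methyl (2E)-2-[(4,4,5,5-tetramethyl-1,3,2-dioxaborolan-2-yl)methyl]penta-2,4-dienoate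
Conditions: B2pin2 (1.1 equiv), Pd2(dba)3 (2.5 mol%), toluene, 50 °C
Reagents that add atoms: bis(pinacolato)diboron, CC1(C)OB(OC1(C)C)B1OC(C)(C)C(C)(C)O1
Why: Palladium-catalysed allylic borylation, in which zerovalent palladium ionises the acetate to a π-allyl–Pd acetate, the acetate activates the diboron for transmetalation, and boron is delivered to the unsubstituted CH2 terminus to give the conjugated dienoate in its more stable geometry with the vinyl group cis to CH2B.

Step 7
Reactants: 6 (Z)-3-methylpent-2-en-4-ynal; 11 methyl (2E)-2-[(pinacolboryl)methyl]penta-2,4-dienoate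
Product: 13 cis-lactone (4S,5S)-5-[(1Z)-2-methylbut-1-en-3-yn-1-yl]-3-methylidene-4-vinyloxolan-2-one, via borate ester 12 (not isolated)
Conditions: (R)-3,3'-bis(2,4,6-triisopropylphenyl)-BINOL hydrogen phosphate (10 mol%), 4 Å MS, toluene, −20 °C to rt; then TsOH·H2O (10 mol%), rt
Reagents that add atoms: none
Why: Brønsted-acid-catalysed allylboration through a closed six-membered chair transition state, in which the chiral phosphoric acid activates the boronate and selects the aldehyde face (absolute configuration) while the vinyl group cis to CH2B is forced axial so that C6–O and the C7 vinyl group end up syn, giving the cis lactone (6S,7S) once the borate closes onto the ester with loss of MeOBpin; a boronate isomer carrying boron at the other diene terminus would lead to the same cis product.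

Step 8
Reactants: 13 cis-lactone (4S,5S)-5-[(1Z)-2-methylbut-1-en-3-yn-1-yl]-3-methylidene-4-vinyloxolan-2-one
Product: 15 trans-lactone (4S,5R)-5-[(1Z)-2-methylbut-1-en-3-yn-1-yl]-3-methylidene-4-vinyloxolan-2-one, via hydroxy acid 14 (not isolated)
Conditions: LiOH (1.5 equiv), THF–H2O, 0 °C; 1 M HCl to pH 5, extraction; then PPh3 (1.5 equiv), DIAD (1.5 equiv), THF, 0 °C
Reagents that add atoms: lithium hydroxide, [Li+].[OH-]
Why: Saponification opens the lactone without touching C6 or C7, and Mitsunobu lactonisation then activates the allylic C6 hydroxyl as an oxyphosphonium ion that the carboxylate displaces intramolecularly (5-exo-tet SN2) with inversion, which converts the cis lactone into the trans lactone with C6 now R.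

Step 9
Reactants: 4 (R)-2-[(4-methoxybenzyl)oxy]-2-methylbut-3-enoic acid; 15 trans-lactone (4S,5R)-5-[(1Z)-2-methylbut-1-en-3-yn-1-yl]-3-methylidene-4-vinyloxolan-2-one
Product: 17 (4S,5R)-5-[(1Z,6R)-6-[(4-methoxybenzyl)oxy]-2,6-dimethyl-5-oxoocta-1,7-dien-3-yn-1-yl]-3-methylidene-4-vinyloxolan-2-one, via acid chloride 16 (not isolated)
Conditions: 4, Me2C=C(Cl)NMe2 (1.1 equiv), CH2Cl2, 0 °C to rt; then 15, CuI (10 mol%), Et3N (2 equiv), THF, rt, argon
Reagents that add atoms: none
Why: The chloroenamine converts the acid into its chloride under neutral conditions that spare the PMB ether, and acylation of the RC≡CCu acetylide (a palladium-free Sonogashira-type ynone synthesis) then forms the C1–C2 bond without ketene formation (no α-hydrogen) and without a palladium species that could ionise the allylic lactone.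

Step 10
Reactants: 17 PMB-protected ynone lactone
Product: 18 (4S,5R)-5-[(1Z,6R)-6-hydroxy-2,6-dimethyl-5-oxoocta-1,7-dien-3-yn-1-yl]-3-methylidene-4-vinyloxolan-2-one
Conditions: DDQ (1.3 equiv), CH2Cl2–pH 7 buffer (10:1), 0 °C
Reagents that add atoms: none
Why: Oxidative PMB cleavage, in which DDQ oxidises only the electron-rich benzyl ether to an oxocarbenium ion that water hydrolyses, while the electron-poor ynone, the lactone and the terminal alkenes are inert and the tertiary C10–O bond is not broken.

Step 11
Reactants: 18 hydroxy-ynone lactone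
Product: 19 (4S,5R)-3-methylidene-5-{(1Z)-2-[(5R)-5-methyl-4-oxo-5-vinyl-4,5-dihydrofuran-2-yl]prop-1-en-1-yl}-4-vinyloxolan-2-one
Conditions: (4-CF3C6H4)3PAuCl (5 mol%), AgOTf (5 mol%), toluene, rt
Reagents that add atoms: none
Why: The cationic phosphine–Au+ species (monovalent gold) activates the ynone for 5-endo-dig addition of the tertiary hydroxyl to C3 and protodeauration gives the 3(2H)-furanone, the established cyclisation of γ-hydroxy alkynones, leaving the Z-alkene, C10 and the lactone unchanged.

Step 12
Reactants: 19 divinyl furanone lactone (6R,7S,10R)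
Product: 20 (4Z,6R,7S,8Z,10R)-3,10-epoxy-1-oxogermacra-2,4,8,11(13)-tetraen-12,6-olide
Conditions: second-generation Grubbs catalyst (H2IMes)(PCy3)Cl2Ru=CHPh (3 × 5 mol%), 1,4-benzoquinone (20 mol%), toluene (1 mM), 80 °C, argon sparge
Reagents that add atoms: none
Why: The Ru=CHPh unit first exchanges onto the unhindered C7 vinyl group, the new Ru=C8 alkylidene adds to the C10 vinyl group to give a ruthenacyclobutane, and cycloreversion releases the ring alkene while the two CH2 termini leave as ethene ([2+2] cycloaddition and cycloreversion). The closest known reaction is ring-closing metathesis of dienes to ten-membered carbocycles in germacranolide-type substrates that already carry an α-methylene lactone. One ring is closed, the ten-membered carbocycle C1–C10, by joining the two terminal alkene carbons as C8=C9; because C3 and C10 are already linked through the furanone oxygen, the new alkene also lies in a nine-membered oxacycle. No stereocentre is formed and C6, C7 and C10 are untouched; the only stereochemical element is the alkene geometry, and in this nine-membered ring, which already holds the Z-C4=C5 alkene and the planar furanone, the E isomer would be severely strained, so the Z-alkene is expected as kinetic and thermodynamic product and the endgame is designed for it. The step needs ring closure to beat oligomerisation and reaction of only two of the five alkenes: high dilution with removal of ethene, the trans lactone and the Z-C4=C5 alkene that turn both vinyl groups to the same side, and the inertness of the trisubstituted conjugated C4=C5, the push-pull furanone C2=C3 and the electron-poor 1,1-disubstituted C11=C13 alkenes should secure this, while benzoquinone suppresses Ru–H migration of the doubly allylic C7 alkene.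

Step 13
Reactants: 20 Z-8,9-didehydro tricycle
Product: 21 8α,9α-dihydroxy-3,10-epoxy-1-oxogermacra-2,4Z,11(13)-trien-12,6α-olide
Conditions: OsO4 (5 mol%), NMO (1.3 equiv), acetone–H2O (5:1), 0 °C
Reagents that add atoms: osmium tetroxide (catalytic oxygen carrier), O=[Os](=O)(=O)=O; N-methylmorpholine N-oxide, C[N+]1([O-])CCOCC1; water, O
Why: Catalytic OsO4 dihydroxylation adds suprafacially to the only isolated, electron-rich alkene (the other three are conjugated or electron-poor) and is expected to come from the α face, which carries only H7 and the tied-back furanone oxygen whereas the β face carries the C14 methyl group and lactone carbon C11, so that C9 is set as in the target (9α-O) and C8 as its epimer (8α-O).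

Step 14
Reactants: 21 8α,9α-diol
Product: 22 9α-hydroxy-8β-(3-methylbutanoyloxy)-3,10-epoxy-1-oxogermacra-2,4Z,11(13)-trien-12,6α-olide
Conditions: PPh3 (2 equiv), DIAD (2 equiv), 3-methylbutanoic acid (2 equiv), THF, 0 °C to rt
Reagents that add atoms: 3-methylbutanoic acid, CC(C)CC(O)=O
Why: Mitsunobu esterification, in which phosphorus activates the less hindered C8 hydroxyl (the cis-diol passing through a dioxaphosphorane), neopentyl C9 cannot undergo displacement and a cis-diol cannot close to an epoxide, so the carboxylate should attack C8 from the β face with inversion and turn the erythro diol into the threo 8β-ester 9α-alcohol.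

Step 15
Reactants: 22 8β-isovalerate 9α-alcohol
Product: 23 (6R,7S,8S,9R,10R)-9-acetoxy-3,10-epoxy-8-(3-methylbutanoyloxy)-1-oxogermacra-2,4Z,11(13)-trien-12,6-olide (target)
Conditions: Ac2O (3 equiv), DMAP (0.2 equiv), pyridine, CH2Cl2, 0 °C
Reagents that add atoms: acetic anhydride, CC(=O)OC(C)=O
Why: DMAP-catalysed acylation of the remaining hindered secondary alcohol proceeds with retention under conditions too mild to move the C8 ester or to add to the methylene lactone.

**Compound list**

1 | 2-methyl-2-vinyloxirane (racemic) | CC1(C=C)CO1 | starting material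
2 | (R)-2-[(4-methoxybenzyl)oxy]-2-methylbut-3-en-1-ol | OC[C@](C)(OCc1ccc(OC)cc1)C=C | intermediate
3 | (R)-2-[(4-methoxybenzyl)oxy]-2-methylbut-3-enal (step 2, not isolated) | O=C[C@](C)(OCc1ccc(OC)cc1)C=C | intermediate
4 | (R)-2-[(4-methoxybenzyl)oxy]-2-methylbut-3-enoic acid | OC(=O)[C@](C)(OCc1ccc(OC)cc1)C=C | intermediate
5 | (Z)-3-methylpent-2-en-4-yn-1-ol | C#C/C(C)=C\CO | starting material
6 | (Z)-3-methylpent-2-en-4-ynal | C#C/C(C)=C\C=O | intermediate
7 | acrolein | C=CC=O | starting material
8 | methyl acrylate | C=CC(=O)OC | starting material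
9 | methyl 3-hydroxy-2-methylidenepent-4-enoate (racemic) | C=CC(O)C(=C)C(=O)OC | intermediate
10 | methyl 3-acetoxy-2-methylidenepent-4-enoate (racemic) | C=CC(OC(C)=O)C(=C)C(=O)OC | intermediate
11 | methyl (2E)-2-[(4,4,5,5-tetramethyl-1,3,2-dioxaborolan-2-yl)methyl]penta-2,4-dienoate | C=C/C=C(\CB1OC(C)(C)C(C)(C)O1)C(=O)OC | intermediate
12 | methyl (3S,4S,5Z)-6-methyl-2-methylidene-4-[(pinacolboryl)oxy]-3-vinyloct-5-en-7-ynoate (step 7, not isolated) | C=C(C(=O)OC)[C@H](C=C)[C@@H](OB1OC(C)(C)C(C)(C)O1)/C=C(/C)C#C | intermediate
13 | cis-lactone (4S,5S)-5-[(1Z)-2-methylbut-1-en-3-yn-1-yl]-3-methylidene-4-vinyloxolan-2-one | C=C1C(=O)O[C@@H](/C=C(/C)C#C)[C@H]1C=C | intermediate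
14 | (3S,4S,5Z)-4-hydroxy-6-methyl-2-methylidene-3-vinyloct-5-en-7-ynoic acid (step 8, not isolated) | C=C(C(O)=O)[C@H](C=C)[C@@H](O)/C=C(/C)C#C | intermediate
15 | trans-lactone (4S,5R)-5-[(1Z)-2-methylbut-1-en-3-yn-1-yl]-3-methylidene-4-vinyloxolan-2-one | C=C1C(=O)O[C@H](/C=C(/C)C#C)[C@H]1C=C | intermediate
16 | (R)-2-[(4-methoxybenzyl)oxy]-2-methylbut-3-enoyl chloride (step 9, not isolated) | ClC(=O)[C@](C)(OCc1ccc(OC)cc1)C=C | intermediate
17 | (4S,5R)-5-[(1Z,6R)-6-[(4-methoxybenzyl)oxy]-2,6-dimethyl-5-oxoocta-1,7-dien-3-yn-1-yl]-3-methylidene-4-vinyloxolan-2-one | C=C1C(=O)O[C@H](/C=C(/C)C#CC(=O)[C@](C)(OCc2ccc(OC)cc2)C=C)[C@H]1C=C | intermediate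
18 | (4S,5R)-5-[(1Z,6R)-6-hydroxy-2,6-dimethyl-5-oxoocta-1,7-dien-3-yn-1-yl]-3-methylidene-4-vinyloxolan-2-one | C=C1C(=O)O[C@H](/C=C(/C)C#CC(=O)[C@](C)(O)C=C)[C@H]1C=C | intermediate
19 | divinyl furanone lactone, (4S,5R)-3-methylidene-5-{(1Z)-2-[(5R)-5-methyl-4-oxo-5-vinyl-4,5-dihydrofuran-2-yl]prop-1-en-1-yl}-4-vinyloxolan-2-one | C=C1C(=O)O[C@H](/C=C(/C)C2=CC(=O)[C@](C)(O2)C=C)[C@H]1C=C | intermediate
20 | (4Z,6R,7S,8Z,10R)-3,10-epoxy-1-oxogermacra-2,4,8,11(13)-tetraen-12,6-olide | C=C1C(=O)O[C@@H]2/C=C(/C)C3=CC(=O)[C@](C)(O3)/C=C\[C@@H]12 | intermediate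
21 | 8α,9α-dihydroxy-3,10-epoxy-1-oxogermacra-2,4Z,11(13)-trien-12,6α-olide | C=C1C(=O)O[C@@H]2/C=C(/C)C3=CC(=O)[C@](C)(O3)[C@H](O)[C@H](O)[C@@H]12 | intermediate
22 | 9α-hydroxy-8β-(3-methylbutanoyloxy)-3,10-epoxy-1-oxogermacra-2,4Z,11(13)-trien-12,6α-olide | C=C1C(=O)O[C@@H]2/C=C(/C)C3=CC(=O)[C@](C)(O3)[C@H](O)[C@@H](OC(=O)CC(C)C)[C@@H]12 | intermediate
23 | (6R,7S,8S,9R,10R)-9-acetoxy-3,10-epoxy-8-(3-methylbutanoyloxy)-1-oxogermacra-2,4Z,11(13)-trien-12,6-olide | C=C1C(=O)O[C@@H]2/C=C(/C)C3=CC(=O)[C@](C)(O3)[C@H](OC(C)=O)[C@@H](OC(=O)CC(C)C)[C@@H]12 | target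

**Totals**

Total step count: 15
Longest linear sequence: 12 steps (steps 4 to 15, from acrolein and methyl acrylate)

**Three steps most likely to fail, riskiest first**

Step 12 (ring closure). The two vinyl groups may react between molecules (dimers and oligomers), or the carbene may fail to turn over at the vinyl group on quaternary C10, because closure has to build the strained bridged bicycle in one event. The fallback changes the order of ring formation. Hydroxy-ynone 18 is cyclised first with (H2IMes)(PCy3)Cl2Ru=CHPh under the same high dilution, before the chain is tied into the furanone, to the ten-membered cyclic hydroxy-ynone F1 (Z-C8=C9). The tertiary C10 hydroxyl is then added across the ring to C3 of the ynone with (4-CF3C6H4)3PAuCl/AgOTf (transannular 5-endo-dig cyclisation), which returns to tricycle 20.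

Step 14 (inverting esterification at C8). Elimination of the activated C8 oxygen toward C7 or C9, or acylation with retention through an acyloxyphosphonium ion, may outrun SN2 displacement at this ring carbon. The fallback is stepwise sulfonate displacement. From diol 21 the C8 hydroxyl alone is converted into the 8α-triflate F2 (Tf2O, pyridine, CH2Cl2, −78 °C; the neopentyl C9 hydroxyl stays free). F2 is then displaced with inversion by cesium 3-methylbutanoate, CsO2CCH2CHMe2 (18-crown-6, toluene, rt), which comes back to ester 22.

Step 13 (dihydroxylation). Poor or reversed facial selectivity, with OsO4 adding to the β face, would set C9 wrongly and C8 correctly.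

Further compounds
F1 | step 12 | (4Z,6R,7S,8Z,10R)-10-hydroxy-1-oxogermacra-4,8,11(13)-trien-2-yn-12,6-olide | C=C1C(=O)O[C@@H]2/C=C(/C)C#CC(=O)[C@](C)(O)/C=C\[C@@H]12
F2 | step 14 | 9α-hydroxy-8α-(trifluoromethanesulfonyloxy)-3,10-epoxy-1-oxogermacra-2,4Z,11(13)-trien-12,6α-olide | C=C1C(=O)O[C@@H]2/C=C(/C)C3=CC(=O)[C@](C)(O3)[C@H](O)[C@H](OS(=O)(=O)C(F)(F)F)[C@@H]12
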